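**Strategy.** Germacranolide numbering is used. The route rests on cutting the lactone at the C7–C11 bond: the trans-fused γ-lactone ring (O–C6–C7–C11–C12) with its neighbouring C8 oxygen is read as a C6-acylated erythro C7,C8-epoxy alcohol. A phosphonoacetate on O6 is deprotonated and its carbanion opens the epoxide at C7 (5-exo, inversion). This closes the lactone, sets C7, frees the C8 hydroxyl for the epoxyangelate and, after in-flask Horner–Wadsworth–Emmons reaction with formaldehyde, installs the C11=C13 methylene. The ten-membered ring is closed last by ring-closing metathesis at C1=C10.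

Key step: step 8

Remark: C9 is carried as a silylated hydroxymethyl group and becomes the carbinol only after O8 is acylated, because a free C8 hydroxyl next to the C14 ester would lactonise; reagents and catalysts are taken as purchased.

Step 1
Reactants: 1 2-{[tert-butyl(dimethyl)silyl]oxy}acetaldehyde
Product: 2 (2E)-4-{[tert-butyl(dimethyl)silyl]oxy}but-2-enal
Conditions: Ph3P=CHCHO, toluene, 80 °C
Reagents that add atoms: (triphenylphosphoranylidene)acetaldehyde, O=CC=P(c1ccccc1)(c1ccccc1)c1ccccc1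
Why: Wittig olefination with the formyl-stabilised ylide should give the (E)-enal under the usual control of stabilised ylides; no stereocentre is formed.

Step 2
Reactants: 2 (2E)-4-{[tert-butyl(dimethyl)silyl]oxy}but-2-enal
Product: 3 (2S,3R)-3-({[tert-butyl(dimethyl)silyl]oxy}methyl)oxirane-2-carbaldehyde
Conditions: 2-{bis[3,5-bis(trifluoromethyl)phenyl][(trimethylsilyl)oxy]methyl}pyrrolidine (10 mol %; catalyst antipode chosen for the 2S,3R epoxide), 35% aq. H2O2, CH2Cl2, rt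
Reagents that add atoms: hydrogen peroxide, OO
Why: Iminium-ion catalysed nucleophilic epoxidation (conjugate addition of H2O2, then closure of the enamine onto the O–O bond) should give the trans-epoxy aldehyde, the diarylprolinol silyl ether shielding one face of the (E)-iminium ion so that C7 and C8 are set as (2S,3R).

Step 3
Reactants: 4 prop-2-yn-1-ol
Product: 6 (2Z)-3-iodo-2-methylprop-2-en-1-ol, via alkenylmagnesium alkoxide 5 (not isolated)
Conditions: MeMgBr (2.5 equiv), CuI (10 mol %), Et2O, −10 °C → rt; then I2, −78 → 0 °C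
Reagents that add atoms: methylmagnesium bromide, C[Mg]Br; iodine, II
Why: Copper-catalysed anti-carbomagnesiation of the propargylic magnesium alkoxide places methyl on the internal carbon and magnesium cis to the CH2O group, and iodinolysis with retention fixes the (Z) geometry; no stereocentre is formed.

Step 4
Reactants: 6 (2Z)-3-iodo-2-methylprop-2-en-1-ol
Product: 7 (2Z)-3-iodo-2-methylprop-2-enal
Conditions: MnO2, CH2Cl2, rt
Reagents that add atoms: none
Why: Allylic oxidation on MnO2 is neutral and heterogeneous and should give the enal without (Z) to (E) isomerisation; no stereocentre is formed.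

Step 5
Reactants: 7 (2Z)-3-iodo-2-methylprop-2-enal
Product: 9 (2R,3S)-2-ethenyl-3-[(1Z)-1-iodoprop-1-en-2-yl]oxirane, via syn-chlorohydrin 8 (not isolated)
Conditions: CH2=CHCH2Cl, LiN(c-C6H11)2, (+)-B-methoxydiisopinocampheylborane [from (−)-α-pinene], BF3·OEt2, Et2O, −95 °C; then 7, −95 °C; then NaOH, H2O2, 0 °C → rt
Reagents that add atoms: 3-chloroprop-1-ene, C=CCCl
Why: (Z)-γ-Chloroallylboration through a closed chair transition state gives the syn chlorohydrin, the isopinocampheyl groups directing attack to the Re face of the aldehyde (sets C3, and C2 relative to it), and during the alkaline peroxide work-up the alkoxide displaces chloride with inversion at C2 to close the cis-vinyl epoxide.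

Step 6
Reactants: 3 (2S,3R)-3-({[tert-butyl(dimethyl)silyl]oxy}methyl)oxirane-2-carbaldehyde; 9 (2R,3S)-2-ethenyl-3-[(1Z)-1-iodoprop-1-en-2-yl]oxirane
Product: 10 (1R,2Z)-1-[(2R,3R)-3-({[tert-butyl(dimethyl)silyl]oxy}methyl)oxiran-2-yl]-3-[(2S,3R)-3-ethenyloxiran-2-yl]but-2-en-1-ol
Conditions: CrCl2 (4 equiv), NiCl2 (2 mol %), DMSO, rt
Reagents that add atoms: none
Why: Nozaki–Hiyama–Kishi coupling: the alkenylchromium formed with retention of the (Z) geometry adds only to the aldehyde, and Felkin–Anh attack anti to the epoxide C–O bond should set C6 as the erythro (6R) epoxy alcohol.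

Step 7
Reactants: 10 (1R,2Z)-1-[(2R,3R)-3-({[tert-butyl(dimethyl)silyl]oxy}methyl)oxiran-2-yl]-3-[(2S,3R)-3-ethenyloxiran-2-yl]but-2-en-1-ol
Product: 11 (1R,2Z)-1-[(2R,3R)-3-({[tert-butyl(dimethyl)silyl]oxy}methyl)oxiran-2-yl]-3-[(2S,3R)-3-ethenyloxiran-2-yl]but-2-en-1-yl 2-(diethoxyphosphoryl)acetate
Conditions: (EtO)2P(O)CH2CO2H, DCC, DMAP (cat.), CH2Cl2, 0 °C → rt
Reagents that add atoms: 2-(diethoxyphosphoryl)acetic acid, CCOP(=O)(OCC)CC(=O)O
Why: Carbodiimide (Steglich-type) esterification of the secondary alcohol under neutral conditions leaves both epoxides and all stereocentres untouched.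

Step 8
Reactants: 11 (1R,2Z)-1-[(2R,3R)-3-({[tert-butyl(dimethyl)silyl]oxy}methyl)oxiran-2-yl]-3-[(2S,3R)-3-ethenyloxiran-2-yl]but-2-en-1-yl 2-(diethoxyphosphoryl)acetate
Product: 13 (4R,5R)-4-[(1S)-2-{[tert-butyl(dimethyl)silyl]oxy}-1-hydroxyethyl]-5-{(1Z)-2-[(2S,3R)-3-ethenyloxiran-2-yl]prop-1-en-1-yl}-3-methylideneoxolan-2-one, via phosphono lactone 12 (not isolated)
Conditions: NaH (1.05 equiv), THF, 0 °C → rt; then (CH2O)n, rt → 40 °C
Reagents that add atoms: formaldehyde (as paraformaldehyde), C=O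
Why: NaH deprotonates the phosphonoacetate and the soft carbanion at C11 attacks the epoxide carbon C7 from the side opposite to the epoxide oxygen (SN2), after which the liberated C8 alkoxide takes the acidic C11 proton and the resulting phosphonate anion undergoes Horner–Wadsworth–Emmons olefination with formaldehyde. The closest known reaction types are the intramolecular epoxide alkylation of stabilised carbanions (epoxynitrile-type cyclisation), the base-induced closure of 2,3-epoxy alcohol carbamates to oxazolidinones through the same O–C(=O)–X tether, and the epoxide/phosphonoacetate route to α-methylene lactones. The only ring closed is the γ-lactone O–C6–C7–C11–C12, formed in the 5-exo-tet mode. C7 is the only new stereocentre and is set by inversion at the epoxide carbon, so the erythro trans-epoxide gives trans-disposed C6 and C7 substituents while C6 and C8 are carried through unchanged. The step needs C- rather than O-alkylation and attack at C7 rather than at C8 or at the remote vinyl epoxide: the phosphonate-stabilised carbanion alkylates on carbon, the five-membered transition state is preferred over the six-membered one as in the carbamate precedent, and the C2–C3 epoxide could only be reached through a seven-membered ring. Moving the charge from oxygen to C11 right after ring closure should keep the C8 alkoxide from shifting the silyl group or adding to the new methylene.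

Step 9
Reactants: 14 methyl (2Z)-2-methylbut-2-enoate (methyl angelate)
Product: 15 (2Z)-2-methylbut-2-en-1-ol
Conditions: i-Bu2AlH (2.2 equiv), CH2Cl2, −78 → 0 °C
Reagents that add atoms: none
Why: Ester reduction by the aluminium hydride gives the allylic alcohol with the (Z) geometry of the angelate retained; no stereocentre is formed.

Step 10
Reactants: 15 (2Z)-2-methylbut-2-en-1-ol
Product: 16 [(2R,3S)-2,3-dimethyloxiran-2-yl]methanol
Conditions: Ti(OiPr)4 (10 mol %), D-(−)-diethyl tartrate (12 mol %), t-BuOOH, 4 Å molecular sieves, CH2Cl2, −20 °C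
Reagents that add atoms: tert-butyl hydroperoxide, CC(C)(C)OO
Why: Sharpless asymmetric epoxidation: the titanium D-(−)-tartrate complex delivers oxygen to the alkene face that gives the (2R,3S) epoxy alcohol, and the cis relation of CH2OH and the C3 methyl follows from the (Z) alkene.

Step 11
Reactants: 16 [(2R,3S)-2,3-dimethyloxiran-2-yl]methanol
Product: 17 (2S,3S)-2,3-dimethyloxirane-2-carboxylic acid
Conditions: TEMPO (20 mol %), PhI(OAc)2 (2.2 equiv), MeCN–H2O (1:1), 0 °C → rt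
Reagents that add atoms: water, O
Why: Oxoammonium (TEMPO) oxidation of the primary alcohol through the aldehyde hydrate gives the glycidic acid; the quaternary C2 cannot epimerise.

Step 12
Reactants: 13 (4R,5R)-4-[(1S)-2-{[tert-butyl(dimethyl)silyl]oxy}-1-hydroxyethyl]-5-{(1Z)-2-[(2S,3R)-3-ethenyloxiran-2-yl]prop-1-en-1-yl}-3-methylideneoxolan-2-one; 17 (2S,3S)-2,3-dimethyloxirane-2-carboxylic acid
Product: 19 (1S)-2-{[tert-butyl(dimethyl)silyl]oxy}-1-[(2R,3S)-2-{(1Z)-2-[(2S,3R)-3-ethenyloxiran-2-yl]prop-1-en-1-yl}-4-methylidene-5-oxooxolan-3-yl]ethyl (2S,3S)-2,3-dimethyloxirane-2-carboxylate, via mixed anhydride 18 (not isolated)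
Conditions: 17, 2,4,6-trichlorobenzoyl chloride, Et3N, THF, rt; then 13, DMAP, toluene, rt
Reagents that add atoms: none
Why: Yamaguchi esterification through the mixed 2,4,6-trichlorobenzoic anhydride acylates the hindered C8 hydroxyl under DMAP catalysis; no stereocentre is touched.

Step 13
Reactants: 19 (1S)-2-{[tert-butyl(dimethyl)silyl]oxy}-1-[(2R,3S)-2-{(1Z)-2-[(2S,3R)-3-ethenyloxiran-2-yl]prop-1-en-1-yl}-4-methylidene-5-oxooxolan-3-yl]ethyl (2S,3S)-2,3-dimethyloxirane-2-carboxylate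
Product: 20 (1S)-2-hydroxy-1-[(2R,3S)-2-{(1Z)-2-[(2S,3R)-3-ethenyloxiran-2-yl]prop-1-en-1-yl}-4-methylidene-5-oxooxolan-3-yl]ethyl (2S,3S)-2,3-dimethyloxirane-2-carboxylate
Conditions: HF·pyridine, pyridine, THF, 0 °C
Reagents that add atoms: none
Why: Fluoride cleavage of the primary silyl ether with pyridine-buffered HF keeps the medium too weakly acidic to open the allylic epoxide and too weakly basic to shift the C8 ester to O9.

Step 14
Reactants: 20 (1S)-2-hydroxy-1-[(2R,3S)-2-{(1Z)-2-[(2S,3R)-3-ethenyloxiran-2-yl]prop-1-en-1-yl}-4-methylidene-5-oxooxolan-3-yl]ethyl (2S,3S)-2,3-dimethyloxirane-2-carboxylate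
Product: 21 (1S)-2-oxo-1-[(2R,3S)-2-{(1Z)-2-[(2S,3R)-3-ethenyloxiran-2-yl]prop-1-en-1-yl}-4-methylidene-5-oxooxolan-3-yl]ethyl (2S,3S)-2,3-dimethyloxirane-2-carboxylate
Conditions: Dess–Martin periodinane, NaHCO3, CH2Cl2, 0 °C → rt
Reagents that add atoms: none
Why: Dess–Martin oxidation under bicarbonate buffer should give the α-acyloxy aldehyde without epimerising C8.

Step 15
Reactants: 21 (1S)-2-oxo-1-[(2R,3S)-2-{(1Z)-2-[(2S,3R)-3-ethenyloxiran-2-yl]prop-1-en-1-yl}-4-methylidene-5-oxooxolan-3-yl]ethyl (2S,3S)-2,3-dimethyloxirane-2-carboxylate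
Product: 23 methyl (3S,4S)-4-{[(2S,3S)-2,3-dimethyloxirane-2-carbonyl]oxy}-4-[(2R,3S)-2-{(1Z)-2-[(2S,3R)-3-ethenyloxiran-2-yl]prop-1-en-1-yl}-4-methylidene-5-oxooxolan-3-yl]-3-hydroxy-2-methylidenebutanoate, via hexafluoroisopropyl ester 22 (not isolated)
Conditions: β-isocupreidine (0.2 equiv), 1,1,1,3,3,3-hexafluoropropan-2-yl acrylate, DMF, −55 °C; then MeOH, Et3N, 0 °C
Reagents that add atoms: 1,1,1,3,3,3-hexafluoropropan-2-yl acrylate, C=CC(=O)OC(C(F)(F)F)C(F)(F)F; methanol, CO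
Why: Asymmetric Morita–Baylis–Hillman reaction: the quinuclidine nitrogen adds to the activated acrylate and the phenolic OH of the catalyst organises the aldol step so that, in the matched pairing with the (8S) α-acyloxy aldehyde, the syn (9S) adduct should form, and the activated hexafluoroisopropyl ester is then exchanged for the methyl ester by methanolysis.

Step 16
Reactants: 23 methyl (3S,4S)-4-{[(2S,3S)-2,3-dimethyloxirane-2-carbonyl]oxy}-4-[(2R,3S)-2-{(1Z)-2-[(2S,3R)-3-ethenyloxiran-2-yl]prop-1-en-1-yl}-4-methylidene-5-oxooxolan-3-yl]-3-hydroxy-2-methylidenebutanoate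
Product: 24 target CNP0291485.3
Conditions: second-generation Hoveyda–Grubbs catalyst, RuCl2(H2IMes)(=CH–C6H4-2-O-i-Pr) (20 mol %), toluene (1 mM), 80 °C
Reagents that add atoms: none
Why: Ring-closing metathesis between the vinyl group of the vinyl epoxide and the α-substituted acrylate closes the ten-membered ring at C1=C10, the ring and the usual preference of acrylate metathesis both placing C2 trans to the ester and cis to C9; no stereocentre is formed.

**Compound list**

1 | 2-{[tert-butyl(dimethyl)silyl]oxy}acetaldehyde | O=CCO[Si](C)(C)C(C)(C)C | starting material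
2 | (2E)-4-{[tert-butyl(dimethyl)silyl]oxy}but-2-enal | O=C/C=C/CO[Si](C)(C)C(C)(C)C | intermediate
3 | (2S,3R)-3-({[tert-butyl(dimethyl)silyl]oxy}methyl)oxirane-2-carbaldehyde | O=C[C@H]1O[C@@H]1CO[Si](C)(C)C(C)(C)C | intermediate
4 | prop-2-yn-1-ol | C#CCO | starting material
5 | bromomagnesium (2Z)-3-(bromomagnesio)-2-methylprop-2-en-1-olate | Br[Mg]OC/C(C)=C\[Mg]Br | intermediate (not isolated)
6 | (2Z)-3-iodo-2-methylprop-2-en-1-ol | OC/C(C)=C\I | intermediate
7 | (2Z)-3-iodo-2-methylprop-2-enal | O=C/C(C)=C\I | intermediate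
8 | (1Z,3S,4S)-4-chloro-1-iodo-2-methylhexa-1,5-dien-3-ol | C=C[C@H](Cl)[C@@H](O)/C(C)=C\I | intermediate (not isolated)
9 | (2R,3S)-2-ethenyl-3-[(1Z)-1-iodoprop-1-en-2-yl]oxirane | C=C[C@H]1O[C@H]1/C(C)=C\I | intermediate
10 | (1R,2Z)-1-[(2R,3R)-3-({[tert-butyl(dimethyl)silyl]oxy}methyl)oxiran-2-yl]-3-[(2S,3R)-3-ethenyloxiran-2-yl]but-2-en-1-ol | O[C@H](/C=C(/C)[C@@H]2O[C@@H]2C=C)[C@H]1O[C@@H]1CO[Si](C)(C)C(C)(C)C | intermediate
11 | (1R,2Z)-1-[(2R,3R)-3-({[tert-butyl(dimethyl)silyl]oxy}methyl)oxiran-2-yl]-3-[(2S,3R)-3-ethenyloxiran-2-yl]but-2-en-1-yl 2-(diethoxyphosphoryl)acetate | CCOP(=O)(OCC)CC(=O)O[C@H](/C=C(/C)[C@@H]2O[C@@H]2C=C)[C@H]1O[C@@H]1CO[Si](C)(C)C(C)(C)C | intermediate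
12 | diethyl [(4R,5R)-4-[(1S)-2-{[tert-butyl(dimethyl)silyl]oxy}-1-hydroxyethyl]-5-{(1Z)-2-[(2S,3R)-3-ethenyloxiran-2-yl]prop-1-en-1-yl}-2-oxooxolan-3-yl]phosphonate (both C3 epimers) | CCOP(=O)(OCC)C1C(=O)O[C@H](/C=C(/C)[C@@H]2O[C@@H]2C=C)[C@H]1[C@H](O)CO[Si](C)(C)C(C)(C)C | intermediate (not isolated)
13 | (4R,5R)-4-[(1S)-2-{[tert-butyl(dimethyl)silyl]oxy}-1-hydroxyethyl]-5-{(1Z)-2-[(2S,3R)-3-ethenyloxiran-2-yl]prop-1-en-1-yl}-3-methylideneoxolan-2-one | C=C1C(=O)O[C@H](/C=C(/C)[C@@H]2O[C@@H]2C=C)[C@H]1[C@H](O)CO[Si](C)(C)C(C)(C)C | intermediate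
14 | methyl (2Z)-2-methylbut-2-enoate (methyl angelate) | C/C=C(/C)C(=O)OC | starting material
15 | (2Z)-2-methylbut-2-en-1-ol | C/C=C(/C)CO | intermediate
16 | [(2R,3S)-2,3-dimethyloxiran-2-yl]methanol | OC[C@@]1(C)O[C@H]1C | intermediate
17 | (2S,3S)-2,3-dimethyloxirane-2-carboxylic acid | OC(=O)[C@@]1(C)O[C@H]1C | intermediate
18 | (2S,3S)-2,3-dimethyloxirane-2-carboxylic 2,4,6-trichlorobenzoic anhydride | O=C(OC(=O)c1c(Cl)cc(Cl)cc1Cl)[C@@]1(C)O[C@H]1C | intermediate (not isolated)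
19 | (1S)-2-{[tert-butyl(dimethyl)silyl]oxy}-1-[(2R,3S)-2-{(1Z)-2-[(2S,3R)-3-ethenyloxiran-2-yl]prop-1-en-1-yl}-4-methylidene-5-oxooxolan-3-yl]ethyl (2S,3S)-2,3-dimethyloxirane-2-carboxylate | C=C1C(=O)O[C@H](/C=C(/C)[C@@H]2O[C@@H]2C=C)[C@H]1[C@H](OC(=O)[C@@]3(C)O[C@H]3C)CO[Si](C)(C)C(C)(C)C | intermediate
20 | (1S)-2-hydroxy-1-[(2R,3S)-2-{(1Z)-2-[(2S,3R)-3-ethenyloxiran-2-yl]prop-1-en-1-yl}-4-methylidene-5-oxooxolan-3-yl]ethyl (2S,3S)-2,3-dimethyloxirane-2-carboxylate | C=C1C(=O)O[C@H](/C=C(/C)[C@@H]2O[C@@H]2C=C)[C@H]1[C@H](OC(=O)[C@@]3(C)O[C@H]3C)CO | intermediate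
21 | (1S)-2-oxo-1-[(2R,3S)-2-{(1Z)-2-[(2S,3R)-3-ethenyloxiran-2-yl]prop-1-en-1-yl}-4-methylidene-5-oxooxolan-3-yl]ethyl (2S,3S)-2,3-dimethyloxirane-2-carboxylate | C=C1C(=O)O[C@H](/C=C(/C)[C@@H]2O[C@@H]2C=C)[C@H]1[C@H](OC(=O)[C@@]3(C)O[C@H]3C)C=O | intermediate
22 | 1,1,1,3,3,3-hexafluoropropan-2-yl (3S,4S)-4-{[(2S,3S)-2,3-dimethyloxirane-2-carbonyl]oxy}-4-[(2R,3S)-2-{(1Z)-2-[(2S,3R)-3-ethenyloxiran-2-yl]prop-1-en-1-yl}-4-methylidene-5-oxooxolan-3-yl]-3-hydroxy-2-methylidenebutanoate | C=C1C(=O)O[C@H](/C=C(/C)[C@@H]2O[C@@H]2C=C)[C@H]1[C@H](OC(=O)[C@@]3(C)O[C@H]3C)[C@@H](O)C(=C)C(=O)OC(C(F)(F)F)C(F)(F)F | intermediate (not isolated)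
23 | methyl (3S,4S)-4-{[(2S,3S)-2,3-dimethyloxirane-2-carbonyl]oxy}-4-[(2R,3S)-2-{(1Z)-2-[(2S,3R)-3-ethenyloxiran-2-yl]prop-1-en-1-yl}-4-methylidene-5-oxooxolan-3-yl]-3-hydroxy-2-methylidenebutanoate | C=C1C(=O)O[C@H](/C=C(/C)[C@@H]2O[C@@H]2C=C)[C@H]1[C@H](OC(=O)[C@@]3(C)O[C@H]3C)[C@@H](O)C(=C)C(=O)OC | intermediate
24 | CNP0291485.3: methyl ester of (2R,3S,6R,7S,8S,9S)-2,3-epoxy-8-{[(2S,3S)-2,3-dimethyloxirane-2-carbonyl]oxy}-9-hydroxygermacra-1(10)E,4Z,11(13)-trien-12,6-olid-14-oic acid | C=C1C(=O)O[C@@H]2/C=C(/C)[C@@H]3O[C@@H]3/C=C(/C(=O)OC)[C@H](O)[C@@H](OC(=O)[C@@]3(C)O[C@H]3C)[C@@H]12 | target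

**Step count and risks**

Total step count: 16. Longest linear sequence: 11 steps (steps 3, 4, 5, 6, 7, 8, 12, 13, 14, 15, 16, from prop-2-yn-1-ol).

Steps most likely to fail:

Step 16 (ring-closing metathesis). The ruthenium alkylidene formed at the vinyl epoxide may be diverted to the lactone exo-methylene (cross-metathesis dimers, an eight-membered by-product), or the ten-membered closure onto the hindered acrylate may be too slow and the catalyst may decompose first. As a fallback the exo-methylene is made only after the ring exists. Setting out from 11, the cyclisation of step 8 is quenched with acetic acid before formaldehyde is added, and phosphono lactone 12 is isolated. Yamaguchi acylation with 18 should give silyl ether F1, buffered HF·pyridine alcohol F2, and Dess–Martin oxidation aldehyde F3. The β-isocupreidine Morita–Baylis–Hillman reaction should give hexafluoroisopropyl ester F4 and, after methanolysis, methyl ester F5. Ring-closing metathesis of F5, in which the acrylate is now the only 1,1-disubstituted alkene, should give macrocyclic phosphonate F6. K2CO3 with aqueous formaldehyde (Horner–Wadsworth–Emmons olefination) then returns to the route at 24.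

Step 15 (Morita–Baylis–Hillman reaction). The aldol step on the hindered α-acyloxy aldehyde may be slow, and the facial selectivity at C9 may be insufficient. As a fallback, setting out from 21, methyl acrylate and DABCO should give the adduct mainly as the (9R) epimer F7 (Felkin–Anh addition). Dess–Martin oxidation should give keto ester F8. Reduction with (S)-2-methyl-CBS-oxazaborolidine and catecholborane at −78 °C (Corey–Bakshi–Shibata reduction, with the enoate vinyl group as the large substituent and reinforced by Felkin–Anh attack anti to the C8 acyloxy group) should give the (9S) alcohol 23, where the route is rejoined.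

Step 6 (Nozaki–Hiyama–Kishi coupling). Chelation of chromium between the aldehyde and epoxide oxygens may erode Felkin–Anh control, so that much of the C6 epimer forms. As a fallback, setting out from the C6-epimer mixture obtained from 3 and 9, Dess–Martin oxidation should give epoxy enone F9. Reduction with Zn(BH4)2 in Et2O at −20 °C (zinc chelated between the ketone and epoxide oxygens, hydride delivered from the face away from the epoxide ring; the known erythro-selective reduction of α,β-epoxy ketones) returns to the route at 10.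

Further compounds
F1 | step 16 | (1S)-2-{[tert-butyl(dimethyl)silyl]oxy}-1-[(2R,3S)-4-(diethoxyphosphoryl)-2-{(1Z)-2-[(2S,3R)-3-ethenyloxiran-2-yl]prop-1-en-1-yl}-5-oxooxolan-3-yl]ethyl (2S,3S)-2,3-dimethyloxirane-2-carboxylate | CCOP(=O)(OCC)C1C(=O)O[C@H](/C=C(/C)[C@@H]2O[C@@H]2C=C)[C@H]1[C@H](OC(=O)[C@@]3(C)O[C@H]3C)CO[Si](C)(C)C(C)(C)C
F2 | step 16 | (1S)-1-[(2R,3S)-4-(diethoxyphosphoryl)-2-{(1Z)-2-[(2S,3R)-3-ethenyloxiran-2-yl]prop-1-en-1-yl}-5-oxooxolan-3-yl]-2-hydroxyethyl (2S,3S)-2,3-dimethyloxirane-2-carboxylate | CCOP(=O)(OCC)C1C(=O)O[C@H](/C=C(/C)[C@@H]2O[C@@H]2C=C)[C@H]1[C@H](OC(=O)[C@@]3(C)O[C@H]3C)CO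
F3 | step 16 | (1S)-1-[(2R,3S)-4-(diethoxyphosphoryl)-2-{(1Z)-2-[(2S,3R)-3-ethenyloxiran-2-yl]prop-1-en-1-yl}-5-oxooxolan-3-yl]-2-oxoethyl (2S,3S)-2,3-dimethyloxirane-2-carboxylate | CCOP(=O)(OCC)C1C(=O)O[C@H](/C=C(/C)[C@@H]2O[C@@H]2C=C)[C@H]1[C@H](OC(=O)[C@@]3(C)O[C@H]3C)C=O
F4 | step 16 | 1,1,1,3,3,3-hexafluoropropan-2-yl (3S,4S)-4-[(2R,3S)-4-(diethoxyphosphoryl)-2-{(1Z)-2-[(2S,3R)-3-ethenyloxiran-2-yl]prop-1-en-1-yl}-5-oxooxolan-3-yl]-4-{[(2S,3S)-2,3-dimethyloxirane-2-carbonyl]oxy}-3-hydroxy-2-methylidenebutanoate | CCOP(=O)(OCC)C1C(=O)O[C@H](/C=C(/C)[C@@H]2O[C@@H]2C=C)[C@H]1[C@H](OC(=O)[C@@]3(C)O[C@H]3C)[C@@H](O)C(=C)C(=O)OC(C(F)(F)F)C(F)(F)F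
F5 | step 16 | methyl (3S,4S)-4-[(2R,3S)-4-(diethoxyphosphoryl)-2-{(1Z)-2-[(2S,3R)-3-ethenyloxiran-2-yl]prop-1-en-1-yl}-5-oxooxolan-3-yl]-4-{[(2S,3S)-2,3-dimethyloxirane-2-carbonyl]oxy}-3-hydroxy-2-methylidenebutanoate | CCOP(=O)(OCC)C1C(=O)O[C@H](/C=C(/C)[C@@H]2O[C@@H]2C=C)[C@H]1[C@H](OC(=O)[C@@]3(C)O[C@H]3C)[C@@H](O)C(=C)C(=O)OC
F6 | step 16 | 11-(diethoxyphosphoryl)-11,13-dihydro analogue of 24 lacking C13 (macrocyclic α-phosphono lactone, both C11 epimers) | CCOP(=O)(OCC)C1C(=O)O[C@@H]2/C=C(/C)[C@@H]3O[C@@H]3/C=C(/C(=O)OC)[C@H](O)[C@@H](OC(=O)[C@@]3(C)O[C@H]3C)[C@@H]12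
F7 | step 15 | methyl (3R,4S)-4-{[(2S,3S)-2,3-dimethyloxirane-2-carbonyl]oxy}-4-[(2R,3S)-2-{(1Z)-2-[(2S,3R)-3-ethenyloxiran-2-yl]prop-1-en-1-yl}-4-methylidene-5-oxooxolan-3-yl]-3-hydroxy-2-methylidenebutanoate (C9 epimer of 23) | C=C1C(=O)O[C@H](/C=C(/C)[C@@H]2O[C@@H]2C=C)[C@H]1[C@H](OC(=O)[C@@]3(C)O[C@H]3C)[C@H](O)C(=C)C(=O)OC
F8 | step 15 | methyl (4S)-4-{[(2S,3S)-2,3-dimethyloxirane-2-carbonyl]oxy}-4-[(2R,3S)-2-{(1Z)-2-[(2S,3R)-3-ethenyloxiran-2-yl]prop-1-en-1-yl}-4-methylidene-5-oxooxolan-3-yl]-2-methylidene-3-oxobutanoate | C=C1C(=O)O[C@H](/C=C(/C)[C@@H]2O[C@@H]2C=C)[C@H]1[C@H](OC(=O)[C@@]3(C)O[C@H]3C)C(=O)C(=C)C(=O)OC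
F9 | step 6 | (2Z)-1-[(2S,3R)-3-({[tert-butyl(dimethyl)silyl]oxy}methyl)oxiran-2-yl]-3-[(2S,3R)-3-ethenyloxiran-2-yl]but-2-en-1-one | O=C(/C=C(/C)[C@@H]2O[C@@H]2C=C)[C@H]1O[C@@H]1CO[Si](C)(C)C(C)(C)C
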